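All runs were computed for an exercise; scatter was added.

Turning one substrate into target is taken here to cost one reagent; zeta carries no reagent reading, so this is an assumption.

the same everywhere: substrate 0.10 M; free catalyst 6.5 mM

| run | reagent | remark |
|---|---|---|
| zeta | 0.14 M | run made earlier |
| flask | 0.0950 M |  |

zeta run (percent of the substrate charged)

| time / min | target / % |
|---|---|
| 2.00 | 4.4 |
| 4.00 | 9.9 |
| 6.00 | 16.8 |
| 10.0 | 25.1 |
| 15.0 | 35.1 |
| 25.0 | 50.6 |

(scatter of a reading: 0.5 percentage points)

- apparent order in reagent when 50% of the substrate are converted (percent change of the rate of making target for one percent more reagent charged)
- apparent order in free catalyst when 50% of the substrate are converted (percent change of the rate of making target for one percent more free catalyst charged)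
- factor on the rate of making target when 50% of the substrate are converted if free catalyst is charged twice over

- no earlier run changes the charge of free catalyst; that part of a forecast is a guess
- no earlier run changes the charge of reagent; that part of a forecast is a guess

In the flask, 50% conversion then uses 0.0500 M of reagent and leaves 0.0450 M. Reagent is the limiting reagent of this flask, its charge 0.0950 M being less than the substrate charge 0.10 M. Let the rate go as the power b of the reagent present. At a fixed conversion x the amount used stays the same when the charge of reagent is raised, so the whole rise falls on the remainder cB − x·cA, which is smaller than the charge. The percent change of that remainder for one percent on the charge is the gearing G, the charge of reagent over what remains of it at that conversion, 2.11 for the flask, and the apparent order in reagent is b·G. For zeta the same rule gives 1.56, less than in the flask.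

With b equal to one the order is G itself, and b is the weak link, since the zeta readings, scattering by 0.5 percentage points, leave it open. At its last reading, after 25.0 min, zeta still holds about 0.0894 M of reagent, whereas the flask at 50% holds less. A saturating dependence on reagent moves toward first order as reagent falls, so this reckoning sets b a little under one and commits to an order in reagent somewhat under G. Free catalyst was never varied, so first order, with a factor of 2 on doubling, is a guess.

The forecast, lower in reagent than this reckoning, gave an order in reagent of 0.4, an order in free catalyst of 0.9 and a factor of 1.87 on doubling free catalyst, reasoning that “any saturation in reagent is weaker and its order higher”.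

The flask gives an order in reagent of 1.8, an order in free catalyst of 1.1, and a factor of 2.35 on doubling free catalyst.

    reagent + free catalyst ⇌ catalyst intermediate A (K = 14.0 M⁻¹, k = 1.57 M⁻¹ s⁻¹)
    catalyst intermediate A → by-product + catalyst intermediate B (k = 0.0143 s⁻¹)
    substrate + catalyst intermediate B ⇌ catalyst intermediate C (K = 6.95 M⁻¹, k = 0.586 M⁻¹ s⁻¹)
    catalyst intermediate C → free catalyst + target (k = 0.480 s⁻¹)
    free catalyst + by-product ⇌ idle complex (K = 52.3 M⁻¹, k = 0.0785 M⁻¹ s⁻¹)

After 15.0 h the flask holds target 95.0%, substrate 5.00% and reagent 0%. Divided by G, the order 1.8 leaves 0.859 as the order in the reagent remaining, and that order times the zeta gearing 1.56 comes to 1.34.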